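Compound numbers are those of the steps and the compound list below. Ring A is the benzene ring of the dihydrobenzofuran, ring B the dihydrofuran ring, ring C the 4-hydroxyphenyl ring; atoms carry benzofuran numbering (O1, C2, C3, C3a, C4–C7, C7a).

## Analysis of the target

Target 19 is a chalcone whose ketone-bearing aryl group is a 2,3-dihydro-1-benzofuran. Ring A carries a methoxy group on C4, hydrogens on C5 and C6, and the (E)-3-(4-hydroxyphenyl)propenoyl group on C7, next to the O1-bearing C7a. There is a single stereocentre, C2 (R), which carries O1, C3, H and a 2-hydroxypropan-2-yl group. With no second centre to relate it to, only absolute control is needed; the E alkene is the other stereo-element. The sensitive groups are the enone (Michael acceptor, reducible, photo-isomerisable), the free phenol of ring C and the tertiary alcohol, which sits β to O1 and eliminates under strong acid. The C2–C3 bond of ring B is also at risk under forcing dehydrogenation, which would give the benzofuran and erase C2. The difficulty lies in ring A, a 1,2,3,4-tetrasubstituted benzene with four different substituents in a fixed order, and in setting a stereocentre that has no handle other than the ether oxygen. The strategy rests on the oxygen pattern of ring A: O1 on C7a and the methoxy oxygen on C4 flank C3a, which carries C3. That is the pattern of cyclohexane-1,3-dione 4 alkylated on its central carbon and closed through one enol oxygen, so ring A can be carried at the dione oxidation level through the ring-forming step and aromatised afterwards.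

## Retrosynthetic reasoning

**19 ⇒ 18.** The last operation is removal of a silyl group from the ring C phenol. The phenol has to be masked only while an organolithium is present, and a silyl ether comes off under buffered fluoride without touching the enone or the tertiary alcohol.

**18 ⇒ 13 + 16.** The C7–C(=O) bond is cut. This keeps the enone out of all redox chemistry on rings A and B and joins two fragments of similar size at the end. Forward, aryl bromide 13 becomes the aryllithium 17 (the tertiary hydroxyl is carried as its lithium alkoxide), which acylates Weinreb amide 16. The amide stops the addition at the ketone stage and keeps the E alkene. Amide 16 comes from acid 14 through amide 15 in two routine steps.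

**13 ⇒ 12 ⇒ 11.** The O-methyl bond and the C7–Br bond are cut in that order. Bromine must enter while the C4 oxygen is still a free hydroxyl, because C7 is para to it. Once the oxygen is methylated, the better-conjugated ring oxygen O1 would steer an electrophile to C5. Methylation after bromination then fixes the pattern.

**11 ⇒ 7.** Ring A is taken back to the cyclohexenone oxidation level. Forward, the vinylogous ester 7 has to lose two hydrogens from C5 and C6. An enolate selenenylation and selenoxide elimination (8, 9, then dienone 10) does this at low temperature, and 10 is the keto tautomer of phenol 11. No metal surface or heat is involved, so C2–C3 stays saturated.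

**7 ⇒ 6.** The tertiary C–O bond of the side chain is cut, back to the prop-1-en-2-yl group. The hydration is placed directly after ring formation for three reasons:
- in 6 the C2–O1 bond is allylic and could be re-ionised by palladium; after hydration it is not;
- the alkene would otherwise have to survive the peroxide of the aromatisation and the electrophilic bromine of the next step;
- the only other alkene in 6 is a tetrasubstituted, donor-substituted enone that does not take part in hydrogen-atom transfer.

**6 ⇒ 3 + 4 (key disconnection).** C3–C3a and O1–C2 are cut, which removes ring B and the stereocentre together and leaves dione 4 and the C5 bis-carbonate 3. The cut is made here because the central carbon of 4 is its only carbon nucleophile, so the attachment at C3a is unambiguous, and because the two oxygens of 4 are equivalent, so either may close the ring. In 3 only the tertiary carbonate is allylic, so the C–C bond must form first, through the monocarbonate 5. The second ionisation then offers a π-allyl complex to the enol oxygen, and a chiral diphosphine on palladium chooses the face. Carbonates are used as leaving groups because each releases its own base, so the reaction runs without added base.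

**3 ⇒ 2 ⇒ 1.** The bis-carbonate comes from diol 2 by double acylation. Diol 2 is made by adding a vinyl Grignard reagent to hydroxy ketone 1. This is preferred to hydrolysis of the corresponding vinyl epoxide, which under acid passes through an allylic cation and also gives the 1,4-diol. The diol is racemic, which is of no consequence because its stereocentre becomes part of a π-allyl complex.

## Alternatives that were turned down

**Alternative 1: benzannulation that builds ring A.**
- Disconnection: ring A itself, at C3a–C7a, C4–C5 and C7–C7a, back to an α-diazo vinyl ketone carrying an ester and a methyl ynol ether. The ynol ether's chain already holds the C2 oxygen as an (S)-methanesulfonate and the tertiary alcohol as a silyl ether.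
- Forward key step: irradiation triggers a Wolff rearrangement to an ester-substituted vinylketene, which adds to the ynol ether. Four-electron ring opening, six-electron closure and tautomerisation give methyl 2-hydroxy-4-methoxy-3-[(2S)-2-(methanesulfonyloxy)-3-methyl-3-(triethylsilyloxy)butyl]benzoate A1. The phenol then displaces the sulfonate with inversion to close ring B, and the ester is elaborated to the enone.
- For: every substituent of ring A is placed by connectivity, so no aromatic substitution has to be steered. On this point it is stronger than the chosen route, which relies on a directing effect for C7.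
- Against: the ynol ether with a sulfonate and a silyl ether is hydrolytically and thermally fragile and needs a sequence of its own, stereocentre included. The diazo ketone needs a diazo transfer. The ring closure is a substitution at a secondary carbon next to a fully substituted one, where elimination competes. The ester still needs two or three steps to become the cinnamoyl ketone.
- Comparison: the chosen strategy gives up some regiochemical certainty at C7. In return it forms ring B and the stereocentre in one catalytic step from two simple components and reaches the target in fewer steps.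

**Alternative 2: three-component carbonylative Heck assembly of the enone.**
- Disconnection: both bonds at the ketone carbon, C7–C(=O) and C(=O)–Cα, back to 2-[(2R)-7-iodo-4-methoxy-2,3-dihydro-1-benzofuran-2-yl]propan-2-ol A3, a one-carbon carbonyl source under pressure, and 4-ethenylphenyl acetate A4.
- Forward key step: zerovalent palladium, formed from Pd(OAc)2 and a bulky phosphine, inserts into the C–I bond. Carbonyl insertion gives the aroyl complex, and alkene insertion and β-hydride elimination give 4-[(E)-3-[(2R)-2-(2-hydroxypropan-2-yl)-4-methoxy-2,3-dihydro-1-benzofuran-7-yl]-3-oxoprop-1-en-1-yl]phenyl acetate A2.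
- For: no stoichiometric organometallic and no low temperature; the free tertiary alcohol is tolerated without an extra equivalent of base; the E geometry follows from the elimination. As an end game it is more economical than the aryllithium acylation used here.
- Against: it is only an end game. A3 still has to be made, with the same stereochemical and regiochemical questions. The electron-rich aryl group flanked by O1 slows carbonyl insertion, so direct arylation of the styrene to a stilbene competes. Pressure equipment is needed.
- Comparison: the chosen end game is stoichiometric, but each elementary step is unambiguous. The main contribution of the chosen strategy lies upstream, where this alternative offers nothing.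

**Alternative 3: cobalt metalloradical C–H alkylation closing C2–C3.**
- Disconnection: C2–C3, back to the N-tosylhydrazone of a benzaldehyde whose ortho oxygen carries an O–CH2–C(CH3)2OH chain.
- Forward key step: base gives the aryldiazomethane, which a divalent cobalt complex [Co(P*)] of a D2-symmetric chiral amidoporphyrin P* converts into a benzylic radical at C3. This abstracts hydrogen from the O–CH2 group and recombines to give 2-[(2R)-7-bromo-4-methoxy-2,3-dihydro-1-benzofuran-2-yl]propan-2-ol A5, which is identical with compound 13 of the chosen route.
- For: bromine, methoxy and the tertiary alcohol are already in place, so no aromatisation, bromination or hydration follows. After its key step this alternative is shorter than the chosen route.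
- Against: the catalyst needs a synthesis of its own. The aldehyde carbon sits between two ortho oxygen substituents, which hinders hydrazone and diazo formation. The hydrogen to be abstracted is next to a fully substituted carbinol carbon, and the free hydroxyl can compete for the radical or carbene. The trisubstituted benzaldehyde precursor is itself a regiochemical problem.
- Comparison: the chosen strategy uses a commercial palladium source and ligand, starting materials of low cost, and a stereo-determining step that is a close relative of established oxygen allylations.

Key step: step 3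

Assumption: the (R,R)-ligand is taken to give the 2R product, by analogy with the closure of ortho-allyl phenols under the same catalyst. The sense is to be confirmed on compound 6, and the (S,S)-ligand is used if it proves opposite.

## Route

Step 1
Reactants: 1 hydroxyacetone (1-hydroxypropan-2-one)
Product: 2 rac-2-methylbut-3-ene-1,2-diol
Conditions: CH2=CHMgBr (2.5 equiv), THF, 0 °C to rt; aq. NH4Cl
Reagents that add atoms: vinylmagnesium bromide, C=C[Mg]Br
Why: Grignard addition to a ketone; the first equivalent is consumed by the hydroxyl and the resulting magnesium alkoxide chelates the ketone for the second. The product is racemic, which is acceptable because this centre is lost on ionisation in step 3.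

Step 2
Reactants: 2 rac-2-methylbut-3-ene-1,2-diol
Product: 3 rac-dimethyl 2-methylbut-3-ene-1,2-diyl dicarbonate
Conditions: ClCO2Me (4 equiv, in two portions), pyridine, DMAP (0.2 equiv), CH2Cl2, 0 °C to rt
Reagents that add atoms: methyl chloroformate, COC(Cl)=O
Why: Acylation through the N-acylpyridinium ion; the primary hydroxyl reacts first and the tertiary allylic one needs DMAP and excess reagent. Weakly basic, alkoxide-free conditions are chosen so that the hydroxy carbonate is not closed to the five-membered cyclic carbonate.

Step 3
Reactants: 3 rac-dimethyl 2-methylbut-3-ene-1,2-diyl dicarbonate; 4 cyclohexane-1,3-dione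
Product: 6 (2R)-2-(prop-1-en-2-yl)-3,5,6,7-tetrahydro-1-benzofuran-4(2H)-one, via monocarbonate 5 (not isolated)
Conditions: Pd2(dba)3·CHCl3 (2.5 mol%), (R,R)-DACH-phenyl ligand N,N'-[(1R,2R)-cyclohexane-1,2-diyl]bis[2-(diphenylphosphanyl)benzamide] (7.5 mol%), CH2Cl2, rt
Reagents that add atoms: none
Why: Zerovalent palladium ionises the only allylic leaving group of 3, the tertiary carbonate, with loss of CO2 and methoxide, which deprotonates 4; both enantiomers of 3 give the same 1,1-disubstituted π-allyl complex. The dione enolate attacks the unsubstituted terminus through its central carbon (C3–C3a); O-allylation is reversible because an allyl enol ether of a 1,3-dione is itself an allylic electrophile, so the material collects as 5, an E/Z mixture in which the remaining carbonate has become allylic. A second ionisation gives a 2-methyl-substituted π-allyl complex, and the enol oxygen attacks its proximal, substituted terminus in a 5-exo closure (O1–C2) that leaves the prop-1-en-2-yl group outside the ring. The closest known reaction type is the palladium-catalysed tandem C-allylation and O-allylation of cyclic 1,3-diones with but-2-ene-1,4-diyl bis-electrophiles to 2-vinyl tetrahydrobenzofuranones, together with the enantioselective closure of ortho-(4-carbonyloxy-3-methylbut-2-enyl)phenols to 2-(prop-1-en-2-yl) dihydrobenzofurans with this ligand class. C2 is the only new stereocentre and is set by the chiral diphosphine in the O–C bond-forming step: the diastereomeric π-allyl complexes interconvert by π–σ–π exchange through the CH2 terminus and the ligand pocket lets one of them close faster (Curtin–Hammett control), the acidity of the dione slowing closure enough for this exchange. The step needs linear first attack (secured by the hindered, fully substituted terminus and by the fact that only the tertiary carbonate can ionise at the start), five- over seven-membered closure (ring size), and O- over C-closure (C-closure would give a spiro vinylcyclopropane that zerovalent palladium reopens).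

Step 4
Reactants: 6 (2R)-2-(prop-1-en-2-yl)-3,5,6,7-tetrahydro-1-benzofuran-4(2H)-one
Product: 7 (2R)-2-(2-hydroxypropan-2-yl)-3,5,6,7-tetrahydro-1-benzofuran-4(2H)-one
Conditions: Co(acac)2 (20 mol%), PhSiH3 (2 equiv), O2 (1 atm), THF, rt
Reagents that add atoms: dioxygen, O=O
Why: Mukaiyama hydration; hydrogen-atom transfer from a cobalt hydride to the 1,1-disubstituted alkene gives the tertiary radical (Markovnikov), which is trapped by O2 and reduced to the alcohol. The tetrasubstituted β-alkoxy enone is too hindered to accept a hydrogen atom, and C2 is not involved.

Step 5
Reactants: 7 (2R)-2-(2-hydroxypropan-2-yl)-3,5,6,7-tetrahydro-1-benzofuran-4(2H)-one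
Product: 11 (2R)-2-(2-hydroxypropan-2-yl)-2,3-dihydro-1-benzofuran-4-ol, via selenide 8 (not isolated), via selenoxide 9 (not isolated), via dienone 10 (not isolated)
Conditions: LiN(i-Pr)2 (2.2 equiv), THF, −78 °C; PhSeBr (1.1 equiv), −78 °C; AcOH, then 30% aq. H2O2, pyridine, 0 °C to rt
Reagents that add atoms: none
Why: After the hydroxyl is deprotonated, the kinetic enolate of the vinylogous ester forms at C5 and is selenenylated; selenoxide syn-elimination toward C6 gives the cross-conjugated dienone 10, the keto tautomer of the phenol, which aromatises at once. No metal surface or heat is used, so C2–C3 stays saturated and C2 is untouched.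

Step 6
Reactants: 11 (2R)-2-(2-hydroxypropan-2-yl)-2,3-dihydro-1-benzofuran-4-ol
Product: 12 (2R)-7-bromo-2-(2-hydroxypropan-2-yl)-2,3-dihydro-1-benzofuran-4-ol
Conditions: NBS (1.0 equiv), DMF, −20 to 0 °C, dark
Reagents that add atoms: N-bromosuccinimide, O=C1CCC(=O)N1Br
Why: Electrophilic aromatic bromination; C7 is para to the free hydroxyl and ortho to O1, and this reagent in DMF favours the position para to a free phenol. The neutral by-product leaves the tertiary alcohol alone.

Step 7
Reactants: 12 (2R)-7-bromo-2-(2-hydroxypropan-2-yl)-2,3-dihydro-1-benzofuran-4-ol
Product: 13 2-[(2R)-7-bromo-4-methoxy-2,3-dihydro-1-benzofuran-2-yl]propan-2-ol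
Conditions: MeI (1.5 equiv), K2CO3 (2 equiv), acetone, 40 °C
Reagents that add atoms: iodomethane, CI
Why: Williamson ether synthesis; the carbonate deprotonates the phenol but not the tertiary alcohol, so only the C4 oxygen is methylated.

Step 8
Reactants: 14 (E)-4-hydroxycinnamic acid
Product: 15 (2E)-3-(4-hydroxyphenyl)-N-methoxy-N-methylprop-2-enamide
Conditions: MeNHOMe·HCl (1.2 equiv), EDC·HCl (1.2 equiv), HOBt (1.2 equiv), N-methylmorpholine (2.5 equiv), DMF, 0 °C to rt
Reagents that add atoms: N,O-dimethylhydroxylamine hydrochloride, CNOC.Cl
Why: Carbodiimide amide coupling through the hydroxybenzotriazole ester; the amine outcompetes the phenol as nucleophile, and any aryl ester formed is aminolysed. The E alkene is not affected.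

Step 9
Reactants: 15 (2E)-3-(4-hydroxyphenyl)-N-methoxy-N-methylprop-2-enamide
Product: 16 (2E)-3-{4-[(tert-butyldimethylsilyl)oxy]phenyl}-N-methoxy-N-methylprop-2-enamide
Conditions: TBSCl (1.2 equiv), imidazole (2.5 equiv), DMF, rt
Reagents that add atoms: tert-butyl(chloro)dimethylsilane, CC(C)(C)[Si](C)(C)Cl
Why: Silylation of the phenol, which removes the acidic proton that would quench the aryllithium of step 10.

Step 10
Reactants: 13 2-[(2R)-7-bromo-4-methoxy-2,3-dihydro-1-benzofuran-2-yl]propan-2-ol; 16 (2E)-3-{4-[(tert-butyldimethylsilyl)oxy]phenyl}-N-methoxy-N-methylprop-2-enamide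
Product: 18 (2E)-3-{4-[(tert-butyldimethylsilyl)oxy]phenyl}-1-[(2R)-2-(2-hydroxypropan-2-yl)-4-methoxy-2,3-dihydro-1-benzofuran-7-yl]prop-2-en-1-one, via aryllithium alkoxide 17 (not isolated)
Conditions: MeLi (1.05 equiv), THF, −78 °C; t-BuLi (2.1 equiv), −78 °C; 16 (1.2 equiv), −78 to −20 °C; aq. NH4Cl
Reagents that add atoms: none
Why: The hydroxyl is first deprotonated, bromine–lithium exchange then gives the aryllithium 17 (stabilised by the adjacent O1), and acyl substitution on the Weinreb amide stops at the ketone stage because the N-methoxy group holds the adduct as a chelate until work-up. A hard aryllithium adds to the amide carbonyl and not to the β-carbon, and the E alkene is carried over unchanged.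

Step 11
Reactants: 18 (2E)-3-{4-[(tert-butyldimethylsilyl)oxy]phenyl}-1-[(2R)-2-(2-hydroxypropan-2-yl)-4-methoxy-2,3-dihydro-1-benzofuran-7-yl]prop-2-en-1-one
Product: 19 (2E)-1-[(2R)-2-(2-hydroxypropan-2-yl)-4-methoxy-2,3-dihydro-1-benzofuran-7-yl]-3-(4-hydroxyphenyl)prop-2-en-1-one
Conditions: n-Bu4NF (1.1 equiv), AcOH (1.2 equiv), THF, 0 °C
Reagents that add atoms: none
Why: Fluoride cleavage of an aryl silyl ether; the acetic acid buffer protonates the phenoxide as it forms, so the enone is not exposed to a free base and the tertiary alcohol is not exposed to acid.

## Compound list

1 | hydroxyacetone (1-hydroxypropan-2-one) | CC(=O)CO | starting material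
2 | rac-2-methylbut-3-ene-1,2-diol | CC(O)(CO)C=C | intermediate
3 | rac-dimethyl 2-methylbut-3-ene-1,2-diyl dicarbonate | COC(=O)OCC(C)(OC(=O)OC)C=C | intermediate
4 | cyclohexane-1,3-dione | O=C1CCCC(=O)C1 | starting material
5 | 4-(2,6-dioxocyclohexyl)-2-methylbut-2-en-1-yl methyl carbonate (E/Z mixture) | COC(=O)OCC(C)=CCC1C(=O)CCCC1=O | intermediate
6 | (2R)-2-(prop-1-en-2-yl)-3,5,6,7-tetrahydro-1-benzofuran-4(2H)-one | O=C1CCCC2=C1C[C@H](C(C)=C)O2 | intermediate
7 | (2R)-2-(2-hydroxypropan-2-yl)-3,5,6,7-tetrahydro-1-benzofuran-4(2H)-one | O=C1CCCC2=C1C[C@H](C(C)(C)O)O2 | intermediate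
8 | (2R)-2-(2-hydroxypropan-2-yl)-5-(phenylselanyl)-3,5,6,7-tetrahydro-1-benzofuran-4(2H)-one (C5 epimers) | O=C1C(CCC2=C1C[C@H](C(C)(C)O)O2)[Se]c1ccccc1 | intermediate
9 | (2R)-5-(benzeneseleninyl)-2-(2-hydroxypropan-2-yl)-3,5,6,7-tetrahydro-1-benzofuran-4(2H)-one | O=C1C(CCC2=C1C[C@H](C(C)(C)O)O2)[Se](=O)c1ccccc1 | intermediate
10 | (2R)-2-(2-hydroxypropan-2-yl)-3,7-dihydro-1-benzofuran-4(2H)-one | O=C1C=CCC2=C1C[C@H](C(C)(C)O)O2 | intermediate
11 | (2R)-2-(2-hydroxypropan-2-yl)-2,3-dihydro-1-benzofuran-4-ol | Oc1cccc2c1C[C@H](C(C)(C)O)O2 | intermediate
12 | (2R)-7-bromo-2-(2-hydroxypropan-2-yl)-2,3-dihydro-1-benzofuran-4-ol | Oc1ccc(Br)c2c1C[C@H](C(C)(C)O)O2 | intermediate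
13 | 2-[(2R)-7-bromo-4-methoxy-2,3-dihydro-1-benzofuran-2-yl]propan-2-ol | COc1ccc(Br)c2c1C[C@H](C(C)(C)O)O2 | intermediate
14 | (E)-4-hydroxycinnamic acid | O=C(O)/C=C/c1ccc(O)cc1 | starting material
15 | (2E)-3-(4-hydroxyphenyl)-N-methoxy-N-methylprop-2-enamide | CON(C)C(=O)/C=C/c1ccc(O)cc1 | intermediate
16 | (2E)-3-{4-[(tert-butyldimethylsilyl)oxy]phenyl}-N-methoxy-N-methylprop-2-enamide | CON(C)C(=O)/C=C/c1ccc(O[Si](C)(C)C(C)(C)C)cc1 | intermediate
17 | lithium 2-[(2R)-7-lithio-4-methoxy-2,3-dihydro-1-benzofuran-2-yl]propan-2-olate | COc1ccc([Li])c2c1C[C@H](C(C)(C)O[Li])O2 | intermediate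
18 | (2E)-3-{4-[(tert-butyldimethylsilyl)oxy]phenyl}-1-[(2R)-2-(2-hydroxypropan-2-yl)-4-methoxy-2,3-dihydro-1-benzofuran-7-yl]prop-2-en-1-one | COc1ccc(C(=O)/C=C/c2ccc(O[Si](C)(C)C(C)(C)C)cc2)c2c1C[C@H](C(C)(C)O)O2 | intermediate
19 | (2E)-1-[(2R)-2-(2-hydroxypropan-2-yl)-4-methoxy-2,3-dihydro-1-benzofuran-7-yl]-3-(4-hydroxyphenyl)prop-2-en-1-one | COc1ccc(C(=O)/C=C/c2ccc(O)cc2)c2c1C[C@H](C(C)(C)O)O2 | target

## Step count and least certain steps

Total step count: 11. Longest linear sequence: 9 steps (steps 1 to 7, 10 and 11, from 1); steps 8 and 9 form a two-step side branch from 14.

**Step 3 (key step).** Two processes can lower the enantiomeric purity. Ring closure may outrun the syn/anti and face exchange of the second π-allyl complex; since 5 forms as an E/Z mixture, the two geometric series could then close with opposite sense. Palladium may also re-ionise the allylic C2–O1 bond of 6, because the enolate of a 1,3-dione is a competent leaving group. A second intermolecular C-allylation of 5 would lower the yield. The fallback sets the stereocentre by an epoxidation and sets out from 4. C-Prenylation of 4 (1-bromo-3-methylbut-2-ene, aqueous KOH) should give 2-(3-methylbut-2-en-1-yl)cyclohexane-1,3-dione F1. O-Methylation with trimethylsilyldiazomethane in methanol/toluene should give 3-methoxy-2-(3-methylbut-2-en-1-yl)cyclohex-2-en-1-one F2. Shi epoxidation of the trisubstituted alkene (L-fructose-derived ketone catalyst, KHSO5, buffered aqueous acetonitrile, 0 °C) is expected to give 2-{[(2S)-3,3-dimethyloxiran-2-yl]methyl}-3-methoxycyclohex-2-en-1-one F3. Warm aqueous NaOH in THF then displaces methoxide from the vinylogous ester, and the dione enolate opens the epoxide at its secondary carbon in a 5-exo closure with inversion. This comes back to the route at 7, so steps 1 to 4 are bypassed.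

**Step 2.** The tertiary allylic hydroxyl may acylate too slowly, and the intermediate hydroxy carbonate may instead close to the five-membered cyclic carbonate with loss of methanol. The fallback sets out from 2: acetic anhydride, triethylamine and DMAP should give rac-2-methylbut-3-ene-1,2-diyl diacetate F4, which cannot cyclise in this way. F4 takes the place of 3 in step 3, with Cs2CO3 (2 equiv) added to form the dione enolate, and the route is rejoined at 6.

**Step 5.** The electron-rich phenol 11 forms in the presence of peroxide and selenium by-products and may be oxidised further or selenenylated on the ring; deprotonation at C7 in place of C5 would also divert material. The fallback sets out from 7. The same kinetic enolate is quenched with N-bromosuccinimide at −78 °C to give (2R)-5-bromo-2-(2-hydroxypropan-2-yl)-3,5,6,7-tetrahydro-1-benzofuran-4(2H)-one F5. Dehydrobromination with Li2CO3 and LiBr in DMF at 110 °C gives dienone 10 and hence 11, with no oxidant present when the phenol appears.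

**Step 6.** Bromination may occur in part at C5, which is ortho to the hydroxyl and para to O1, or twice. The fallback replaces the directing effect of the hydroxyl by a directed lithiation and sets out from 11. Silylation with chlorotri(propan-2-yl)silane and imidazole gives 2-[(2R)-4-{[tri(propan-2-yl)silyl]oxy}-2,3-dihydro-1-benzofuran-2-yl]propan-2-ol F6. With n-BuLi (2.3 equiv) and TMEDA in diethyl ether, the alkoxide forms and O1 directs lithiation to C7, the bulky silyl ether shielding C5. Quenching with 1,2-dibromotetrafluoroethane gives 2-[(2R)-7-bromo-4-{[tri(propan-2-yl)silyl]oxy}-2,3-dihydro-1-benzofuran-2-yl]propan-2-ol F7. n-Bu4NF removes the silyl group and the route is rejoined at 12.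

**Step 10.** The aryllithium may add to the β-carbon of the cinnamoyl amide, attack silicon, or be incompletely formed because of aggregation with the alkoxide. The fallback builds the enone by condensation and sets out from 13. The same dianion is quenched with N-methoxy-N-methylacetamide to give 1-[(2R)-2-(2-hydroxypropan-2-yl)-4-methoxy-2,3-dihydro-1-benzofuran-7-yl]ethan-1-one F8. A Claisen–Schmidt condensation of F8 with 4-hydroxybenzaldehyde (KOH, ethanol, rt to 40 °C) should give the E enone directly and comes back to the route at 19, bypassing steps 8, 9 and 11.

## Further compounds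

F1 | step 3 | 2-(3-methylbut-2-en-1-yl)cyclohexane-1,3-dione | CC(C)=CCC1C(=O)CCCC1=O
F2 | step 3 | 3-methoxy-2-(3-methylbut-2-en-1-yl)cyclohex-2-en-1-one | COC1=C(CC=C(C)C)C(=O)CCC1
F3 | step 3 | 2-{[(2S)-3,3-dimethyloxiran-2-yl]methyl}-3-methoxycyclohex-2-en-1-one | COC1=C(C[C@@H]2OC2(C)C)C(=O)CCC1
F4 | step 2 | rac-2-methylbut-3-ene-1,2-diyl diacetate | CC(=O)OCC(C)(OC(C)=O)C=C
F5 | step 5 | (2R)-5-bromo-2-(2-hydroxypropan-2-yl)-3,5,6,7-tetrahydro-1-benzofuran-4(2H)-one | O=C1C(Br)CCC2=C1C[C@H](C(C)(C)O)O2
F6 | step 6 | 2-[(2R)-4-{[tri(propan-2-yl)silyl]oxy}-2,3-dihydro-1-benzofuran-2-yl]propan-2-ol | CC(C)[Si](Oc1cccc2c1C[C@H](C(C)(C)O)O2)(C(C)C)C(C)C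
F7 | step 6 | 2-[(2R)-7-bromo-4-{[tri(propan-2-yl)silyl]oxy}-2,3-dihydro-1-benzofuran-2-yl]propan-2-ol | CC(C)[Si](Oc1ccc(Br)c2c1C[C@H](C(C)(C)O)O2)(C(C)C)C(C)C
F8 | step 10 | 1-[(2R)-2-(2-hydroxypropan-2-yl)-4-methoxy-2,3-dihydro-1-benzofuran-7-yl]ethan-1-one | COc1ccc(C(C)=O)c2c1C[C@H](C(C)(C)O)O2
A1 | alternative 1 | methyl 2-hydroxy-4-methoxy-3-[(2S)-2-(methanesulfonyloxy)-3-methyl-3-(triethylsilyloxy)butyl]benzoate | COC(=O)c1ccc(OC)c(C[C@H](OS(C)(=O)=O)C(C)(C)O[Si](CC)(CC)CC)c1O
A2 | alternative 2 | 4-[(E)-3-[(2R)-2-(2-hydroxypropan-2-yl)-4-methoxy-2,3-dihydro-1-benzofuran-7-yl]-3-oxoprop-1-en-1-yl]phenyl acetate | COc1ccc(C(=O)/C=C/c2ccc(OC(C)=O)cc2)c2c1C[C@H](C(C)(C)O)O2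
A3 | alternative 2 | 2-[(2R)-7-iodo-4-methoxy-2,3-dihydro-1-benzofuran-2-yl]propan-2-ol | COc1ccc(I)c2c1C[C@H](C(C)(C)O)O2
A4 | alternative 2 | 4-ethenylphenyl acetate | CC(=O)Oc1ccc(C=C)cc1
A5 | alternative 3 | 2-[(2R)-7-bromo-4-methoxy-2,3-dihydro-1-benzofuran-2-yl]propan-2-ol | COc1ccc(Br)c2c1C[C@H](C(C)(C)O)O2
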